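**Strategy.** The route rests on making ring A of the upper flavan last, by benzannulation. Ring A is a resorcinol whose oxygens sit on C7 and C8a and which meets the congested diaryl-substituted C4 through C4a. C4 can therefore first be set, attached to C8 of the epigallocatechin unit, as a stereocentre carrying only a small vinyl group. Irradiation of a dienyl diazoketone with benzyloxyacetylene then forms C5–C6, C6–C7, C8–C8a and C4a–C8a in one operation and delivers ring A as a free C8a phenol with C7 already etherified. The precursor is an (E)-1-diazohept-3-en-2-one whose chain C5 bears the hexa-O-benzyl-epigallocatechin-8-yl group and whose chain C7 is a silylated (R)-4-benzyloxyphenyl carbinol.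

Key step: step 11

**Assumptions and design notes**
- Target stereochemistry as read from the SMILES: upper unit (2S,4R), 2,4-trans; lower unit (2R,3R)-epigallocatechin, joined C4→C8. The diazoketone and the benzannulation product were checked against this: C4 is R, the carbinol is R and is inverted to 2S on ring closure.
- The C7 oxygen enters as a benzyl ether (from benzyloxyacetylene), not as a silyl ether. The carbinol silyl ether is then the only silicon group, so fluoride cleaves it without competition from a more fluoride-labile aryl silyl ether. No acid is needed, which matters because the 4-benzyloxybenzylic carbinol ionises under acid. C7 is freed in the final hydrogenolysis.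
- Assumption: the sense of induction of the chiral diene in step 5 follows the usual model. Both ligand enantiomers are available, and the one that puts vinyl on the Si face of C-β of 8 is used.
- Compounds 1, 7, 9, 13, 17 and 18 are purchased. Compound 21 is kept as a cold solution because benzyl alkynyl ethers rearrange on warming.

**Route**

Step 1
Reactants: 1 (−)-epigallocatechin
Product: 3 hexa-O-benzyl-epigallocatechin, via penta-O-benzyl-epigallocatechin 2 (not isolated)
Conditions: BnBr (7 equiv), K2CO3, DMF, rt, argon; then NaH, Bu4NI (cat.), 0 °C to rt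
Reagents that add atoms: benzyl bromide BrCc1ccccc1
Why: Williamson etherification in two stages of basicity, the five phenols with carbonate and then the C3 alkoxide with hydride; no stereocentre is touched, and C2 cannot epimerise once the ring B phenols are capped.

Step 2
Reactants: 3 hexa-O-benzyl-epigallocatechin
Product: 4 8-bromo-hexa-O-benzyl-epigallocatechin
Conditions: NBS (1.0 equiv), CH2Cl2, −78 °C to 0 °C
Reagents that add atoms: N-bromosuccinimide O=C1CCC(=O)N1Br
Why: Electrophilic aromatic bromination; in 5,7-di-O-benzyl flavan-3-ol ethers C8, flanked by O1 and the C7 ether, is the most reactive ring A position, so one equivalent at low temperature should brominate there only.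

Step 3
Reactants: 4 8-bromo-hexa-O-benzyl-epigallocatechin
Product: 6 8-formyl-hexa-O-benzyl-epigallocatechin, via 8-lithio arene 5 (not isolated)
Conditions: n-BuLi (1.1 equiv), THF, −78 °C; DMF, −78 °C to 0 °C; aq NH4Cl
Reagents that add atoms: N,N-dimethylformamide CN(C)C=O; n-butyllithium [Li]CCCC (lithium in 5 only)
Why: Bromine–lithium exchange followed by formylation of the aryllithium with DMF; at −78 °C the benzyl ethers and the two stereocentres are not affected.

Step 4
Reactants: 6 8-formyl-hexa-O-benzyl-epigallocatechin; 7 4′-benzyloxyacetophenone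
Product: 8 (E)-chalcone
Conditions: KOH (aq, cat.), EtOH/THF, rt to 40 °C
Reagents that add atoms: none
Why: Claisen–Schmidt condensation; the aldehyde cannot enolise, dehydration of the aldol is driven by conjugation and gives the (E)-enone, and with all phenols capped the flavan stereocentres are base-stable.

Step 5
Reactants: 8 (E)-chalcone; 9 potassium vinyltrifluoroborate
Product: 10 (3R)-3-vinyl ketone
Conditions: [Rh(C2H4)2Cl]2 (3 mol %), (1S,4S)-2,5-diphenylbicyclo[2.2.2]octa-2,5-diene (7 mol %), 9 (3 equiv), Et3N, toluene/H2O 10:1, 60 °C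
Reagents that add atoms: none
Why: Rh-catalysed Hayashi–Miyaura conjugate addition, in which a vinyl–Rh species inserts the enone and the Rh enolate is protonated by water; the chiral diene controls the face (Si face of C-β, giving 3R), the epigallocatechin stereocentres being too remote to compete.

Step 6
Reactants: 10 (3R)-3-vinyl ketone
Product: 11 (1R,3R)-carbinol
Conditions: (S)-2-methyl-CBS-oxazaborolidine (20 mol %), catecholborane (2 equiv), toluene, −78 °C to −40 °C
Reagents that add atoms: none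
Why: Corey–Bakshi–Shibata reduction, in which the (S)-oxazaborolidine places the aryl group as the large substituent and delivers hydride to give the (R)-carbinol under catalyst control; catecholborane is used because BH3 would hydroborate the vinyl group.

Step 7
Reactants: 11 (1R,3R)-carbinol
Product: 12 TBS ether of the carbinol
Conditions: TBSCl, imidazole, DMF, rt
Reagents that add atoms: tert-butyldimethylsilyl chloride CC(C)(C)[Si](C)(C)Cl
Why: Imidazole-promoted O-silylation of the only free hydroxyl; the configuration at the carbinol is retained because the C–O bond is not broken.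

Step 8
Reactants: 12 TBS ether of the carbinol; 13 methyl vinyl ketone
Product: 14 (E)-methyl enone
Conditions: second-generation Hoveyda–Grubbs catalyst RuCl2(H2IMes)(=CH–C6H4-2-OiPr) (5 mol %), 13 (5 equiv), CH2Cl2, 40 °C
Reagents that add atoms: none
Why: Olefin cross-metathesis of a terminal alkene with an electron-poor enone that homodimerises slowly, so the cross product should form selectively as the (E)-enone; the allylic stereocentre takes no part.

Step 9
Reactants: 14 (E)-methyl enone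
Product: 16 (E)-diazo enone, via trifluoroacetyl diketone 15 (not isolated)
Conditions: LiN(SiMe3)2 (1.1 equiv), THF, −78 °C; CF3CO2CH2CF3 (1.2 equiv); cold dilute HCl wash; then MsN3 (1.5 equiv), Et3N (1.5 equiv), H2O (1 equiv), MeCN, rt
Reagents that add atoms: methanesulfonyl azide CS(=O)(=O)N=[N+]=[N-]; 2,2,2-trifluoroethyl trifluoroacetate O=C(OCC(F)(F)F)C(F)(F)F (acyl group in 15 only)
Why: Detrifluoroacetylative diazo transfer, in which the methyl (α′) proton is removed under kinetic control at −78 °C, the enolate is trifluoroacetylated, and the sulfonyl azide transfers the diazo group with loss of the trifluoroacetyl group under mild amine conditions; the more hindered γ-hydrogen at chain C5 should not be abstracted, so that centre is retained.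

Step 10
Reactants: 17 benzyl alcohol; 18 trichloroethylene
Product: 21 benzyloxyacetylene, via benzyl dichlorovinyl ether 19 (not isolated), via lithium benzyloxyacetylide 20 (not isolated)
Conditions: KH (1.2 equiv), THF, 0 °C; 18, −50 °C to rt; n-BuLi (2.3 equiv), −78 °C; MeOH, −78 °C; stored as a cold solution
Reagents that add atoms: n-butyllithium [Li]CCCC (lithium in 20 only)
Why: Alkoxide addition–elimination on trichloroethylene gives the 1,2-dichlorovinyl ether, and n-BuLi then effects dehydrochlorination and chlorine–lithium exchange to the lithium alkoxyacetylide, which is protonated cold (the known one-flask synthesis of alkoxyacetylenes from alcohols).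

Step 11
Reactants: 16 (E)-diazo enone; 21 benzyloxyacetylene
Product: 26 ring A phenol (C8a–OH free; C7–OBn), via vinylketene 22 (not isolated), via vinylcyclobutenone 23 (not isolated), via dienylketene 24 (not isolated), via cyclohexadienone 25 (not isolated)
Conditions: hν (450 W medium-pressure Hg lamp, Pyrex), 21 (3 equiv), ClCH2CH2Cl (0.02 M, degassed), 20 °C; excess 21 removed in vacuo; toluene, 80 °C
Reagents that add atoms: none
Why: Light expels N2 from 16 and the alkenyl group migrates (Wolff rearrangement, forming C5–C6) to give vinylketene 22, whose electrophilic carbonyl carbon adds to the unsubstituted, nucleophilic carbon of the ynol ether in a [2+2] cycloaddition (C8–C8a and C6–C7) to give cyclobutenone 23. Warming opens 23 by 4π electrocyclic cleavage to dienylketene 24, which closes ring A by thermal 6π electrocyclisation (C4a–C8a) to dienone 25 and tautomerises to phenol 26. The closest known reaction type is the Danheiser benzannulation in its photochemical Wolff variant, in which α-diazo enones and alkoxy- or siloxyalkynes give resorcinol monoethers. No stereocentre is created (the sp3 ring carbons of 23 and 25 vanish on aromatisation), and in the neutral medium the allylic C4–H and the carbinol centre should stay untouched. The step needs regioselectivity (the oxygen of 21 must end on C7, meta to the new hydroxyl), which the ketene/ynol ether polarity secures, and chemoselective capture of 22, which the capped hydroxyl groups, the excess of 21 and dilution secure. Because benzyl alkynyl ethers rearrange on heating, irradiation is run cold and the excess is stripped before the thermal stage.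

Step 12
Reactants: 26 ring A phenol
Product: 27 phenol carbinol
Conditions: Bu4NF (3 equiv), THF, 0 °C to rt; aq NH4Cl
Reagents that add atoms: none
Why: Fluoride-induced desilylation of the only silyl ether, driven by Si–F bond formation; benzyl ethers and the phenol are inert and no acid reaches the ionisable benzylic carbinol.

Step 13
Reactants: 27 phenol carbinol
Product: 28 (2S,4R)-octa-O-benzyl flavan dimer
Conditions: PPh3 (1.5 equiv), DIAD (1.5 equiv), toluene (0.01 M), 0 °C to rt
Reagents that add atoms: none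
Why: Intramolecular Mitsunobu etherification, in which the C8a phenol (the only acidic OH) displaces the oxyphosphonium of the (R)-carbinol in a six-membered SN2 closure with inversion, setting 2S and hence the 2,4-trans ring C; the non-polar solvent and low temperature disfavour ionisation of the benzylic centre.

Step 14
Reactants: 28 (2S,4R)-octa-O-benzyl flavan dimer
Product: 29 target CNP0220331.1
Conditions: H2 (1 atm), Pd(OH)2/C, THF/MeOH 1:1, rt; filtered under argon
Reagents that add atoms: none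
Why: Catalytic hydrogenolysis of the eight O-benzyl groups under neutral conditions; the cyclic C2–O1 benzylic ether bonds and the C4–C8 carbon–carbon bond should be cleaved far more slowly than O-benzyl groups, and no stereocentre is affected.

**Compound list**

1 | (−)-epigallocatechin, (2R,3R) | O[C@@H]1Cc2c(O)cc(O)cc2O[C@@H]1c1cc(O)c(O)c(O)c1 | starting material
2 | 5,7,3′,4′,5′-penta-O-benzyl-epigallocatechin (3-OH free) | c1c(OCc3ccccc3)cc(OCc3ccccc3)c2c1O[C@H](c4cc(OCc5ccccc5)c(OCc5ccccc5)c(OCc5ccccc5)c4)[C@H](O)C2 | intermediate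
3 | 3,5,7,3′,4′,5′-hexa-O-benzyl-epigallocatechin | c1c(OCc3ccccc3)cc(OCc3ccccc3)c2c1O[C@H](c4cc(OCc5ccccc5)c(OCc5ccccc5)c(OCc5ccccc5)c4)[C@H](OCc3ccccc3)C2 | intermediate
4 | 8-bromo-hexa-O-benzyl-epigallocatechin | Brc1c(OCc3ccccc3)cc(OCc3ccccc3)c2c1O[C@H](c4cc(OCc5ccccc5)c(OCc5ccccc5)c(OCc5ccccc5)c4)[C@H](OCc3ccccc3)C2 | intermediate
5 | 8-lithio-hexa-O-benzyl-epigallocatechin | [Li]c1c(OCc3ccccc3)cc(OCc3ccccc3)c2c1O[C@H](c4cc(OCc5ccccc5)c(OCc5ccccc5)c(OCc5ccccc5)c4)[C@H](OCc3ccccc3)C2 | intermediate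
6 | 8-formyl-hexa-O-benzyl-epigallocatechin | O=Cc1c(OCc3ccccc3)cc(OCc3ccccc3)c2c1O[C@H](c4cc(OCc5ccccc5)c(OCc5ccccc5)c(OCc5ccccc5)c4)[C@H](OCc3ccccc3)C2 | intermediate
7 | 4′-benzyloxyacetophenone | CC(=O)c1ccc(OCc2ccccc2)cc1 | starting material
8 | (E)-1-(4-benzyloxyphenyl)-3-(hexa-O-benzyl-epigallocatechin-8-yl)prop-2-en-1-one | O=C(/C=C/c1c(OCc3ccccc3)cc(OCc3ccccc3)c2c1O[C@H](c4cc(OCc5ccccc5)c(OCc5ccccc5)c(OCc5ccccc5)c4)[C@H](OCc3ccccc3)C2)c1ccc(OCc2ccccc2)cc1 | intermediate
9 | potassium vinyltrifluoroborate | C=C[B-](F)(F)F.[K+] | starting material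
10 | (3R)-1-(4-benzyloxyphenyl)-3-(hexa-O-benzyl-epigallocatechin-8-yl)pent-4-en-1-one | C=C[C@H](c1c(OCc3ccccc3)cc(OCc3ccccc3)c2c1O[C@H](c4cc(OCc5ccccc5)c(OCc5ccccc5)c(OCc5ccccc5)c4)[C@H](OCc3ccccc3)C2)CC(=O)c1ccc(OCc2ccccc2)cc1 | intermediate
11 | (1R,3R)-1-(4-benzyloxyphenyl)-3-(hexa-O-benzyl-epigallocatechin-8-yl)pent-4-en-1-ol | C=C[C@H](c1c(OCc3ccccc3)cc(OCc3ccccc3)c2c1O[C@H](c4cc(OCc5ccccc5)c(OCc5ccccc5)c(OCc5ccccc5)c4)[C@H](OCc3ccccc3)C2)C[C@@H](O)c1ccc(OCc2ccccc2)cc1 | intermediate
12 | tert-butyldimethylsilyl ether of 11, (1R,3R) | C=C[C@H](c1c(OCc3ccccc3)cc(OCc3ccccc3)c2c1O[C@H](c4cc(OCc5ccccc5)c(OCc5ccccc5)c(OCc5ccccc5)c4)[C@H](OCc3ccccc3)C2)C[C@@H](O[Si](C)(C)C(C)(C)C)c1ccc(OCc2ccccc2)cc1 | intermediate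
13 | methyl vinyl ketone | CC(=O)C=C | starting material
14 | (3E,5R,7R)-7-(4-benzyloxyphenyl)-7-(tert-butyldimethylsilyloxy)-5-(hexa-O-benzyl-epigallocatechin-8-yl)hept-3-en-2-one | CC(=O)/C=C/[C@H](c1c(OCc3ccccc3)cc(OCc3ccccc3)c2c1O[C@H](c4cc(OCc5ccccc5)c(OCc5ccccc5)c(OCc5ccccc5)c4)[C@H](OCc3ccccc3)C2)C[C@@H](O[Si](C)(C)C(C)(C)C)c1ccc(OCc2ccccc2)cc1 | intermediate
15 | 1-trifluoroacetyl derivative of 14 (1,1,1-trifluoro-2,4-dioxo-oct-5-ene chain; mainly enolised) | O=C(CC(=O)C(F)(F)F)/C=C/[C@H](c1c(OCc3ccccc3)cc(OCc3ccccc3)c2c1O[C@H](c4cc(OCc5ccccc5)c(OCc5ccccc5)c(OCc5ccccc5)c4)[C@H](OCc3ccccc3)C2)C[C@@H](O[Si](C)(C)C(C)(C)C)c1ccc(OCc2ccccc2)cc1 | intermediate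
16 | (3E,5R,7R)-1-diazo-7-(4-benzyloxyphenyl)-7-(tert-butyldimethylsilyloxy)-5-(hexa-O-benzyl-epigallocatechin-8-yl)hept-3-en-2-one | [N-]=[N+]=CC(=O)/C=C/[C@H](c1c(OCc3ccccc3)cc(OCc3ccccc3)c2c1O[C@H](c4cc(OCc5ccccc5)c(OCc5ccccc5)c(OCc5ccccc5)c4)[C@H](OCc3ccccc3)C2)C[C@@H](O[Si](C)(C)C(C)(C)C)c1ccc(OCc2ccccc2)cc1 | intermediate
17 | benzyl alcohol | OCc1ccccc1 | starting material
18 | trichloroethylene | ClC=C(Cl)Cl | starting material
19 | benzyl (E)-1,2-dichlorovinyl ether | Cl/C=C(/Cl)OCc1ccccc1 | intermediate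
20 | lithium benzyloxyacetylide | [Li]C#COCc1ccccc1 | intermediate
21 | benzyloxyacetylene (benzyl ethynyl ether) | C#COCc1ccccc1 | intermediate
22 | vinylketene from Wolff rearrangement of 16 (3E, 5R, 7R) | O=C=C/C=C/[C@H](c1c(OCc3ccccc3)cc(OCc3ccccc3)c2c1O[C@H](c4cc(OCc5ccccc5)c(OCc5ccccc5)c(OCc5ccccc5)c4)[C@H](OCc3ccccc3)C2)C[C@@H](O[Si](C)(C)C(C)(C)C)c1ccc(OCc2ccccc2)cc1 | intermediate
23 | 3-benzyloxy-4-alkenylcyclobut-2-enone (ring sp3 centre not defined) | O=C1C=C(OCc2ccccc2)C1/C=C/[C@H](c1c(OCc3ccccc3)cc(OCc3ccccc3)c2c1O[C@H](c4cc(OCc5ccccc5)c(OCc5ccccc5)c(OCc5ccccc5)c4)[C@H](OCc3ccccc3)C2)C[C@@H](O[Si](C)(C)C(C)(C)C)c1ccc(OCc2ccccc2)cc1 | intermediate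
24 | 3-benzyloxy-(3E,5E)-dienylketene | O=C=C/C(OCc1ccccc1)=C\C=C\[C@H](c1c(OCc3ccccc3)cc(OCc3ccccc3)c2c1O[C@H](c4cc(OCc5ccccc5)c(OCc5ccccc5)c(OCc5ccccc5)c4)[C@H](OCc3ccccc3)C2)C[C@@H](O[Si](C)(C)C(C)(C)C)c1ccc(OCc2ccccc2)cc1 | intermediate
25 | 3-benzyloxy-6-substituted cyclohexa-2,4-dienone (ring sp3 centre not defined) | O=C1C=C(OCc2ccccc2)C=CC1[C@H](c1c(OCc3ccccc3)cc(OCc3ccccc3)c2c1O[C@H](c4cc(OCc5ccccc5)c(OCc5ccccc5)c(OCc5ccccc5)c4)[C@H](OCc3ccccc3)C2)C[C@@H](O[Si](C)(C)C(C)(C)C)c1ccc(OCc2ccccc2)cc1 | intermediate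
26 | 5-benzyloxy-2-[(1R,3R)-3-(4-benzyloxyphenyl)-3-(tert-butyldimethylsilyloxy)-1-(hexa-O-benzyl-epigallocatechin-8-yl)propyl]phenol | Oc1cc(OCc2ccccc2)ccc1[C@H](c1c(OCc3ccccc3)cc(OCc3ccccc3)c2c1O[C@H](c4cc(OCc5ccccc5)c(OCc5ccccc5)c(OCc5ccccc5)c4)[C@H](OCc3ccccc3)C2)C[C@@H](O[Si](C)(C)C(C)(C)C)c1ccc(OCc2ccccc2)cc1 | intermediate
27 | 5-benzyloxy-2-[(1R,3R)-3-(4-benzyloxyphenyl)-3-hydroxy-1-(hexa-O-benzyl-epigallocatechin-8-yl)propyl]phenol | Oc1cc(OCc2ccccc2)ccc1[C@H](c1c(OCc3ccccc3)cc(OCc3ccccc3)c2c1O[C@H](c4cc(OCc5ccccc5)c(OCc5ccccc5)c(OCc5ccccc5)c4)[C@H](OCc3ccccc3)C2)C[C@@H](O)c1ccc(OCc2ccccc2)cc1 | intermediate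
28 | (2S,4R)-7-benzyloxy-2-(4-benzyloxyphenyl)-4-(hexa-O-benzyl-epigallocatechin-8-yl)chroman | C(c9ccccc9)Oc6ccc([C@@H]7C[C@@H](c1c(OCc3ccccc3)cc(OCc3ccccc3)c2c1O[C@H](c4cc(OCc5ccccc5)c(OCc5ccccc5)c(OCc5ccccc5)c4)[C@H](OCc3ccccc3)C2)c8ccc(OCc9ccccc9)cc8O7)cc6 | intermediate
29 | CNP0220331.1, (2S,4R)-4′,7-dihydroxyflavan-(4→8)-(−)-epigallocatechin | Oc1ccc([C@@H]2C[C@@H](c3c(O)cc(O)c4c3O[C@H](c3cc(O)c(O)c(O)c3)[C@H](O)C4)c3ccc(O)cc3O2)cc1 | target

**Totals.** Total step count: 14. Longest linear sequence: 13 steps (steps 1–9 and 11–14); step 10 is a one-step side branch.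

**Three steps most likely to fail**

Step 11. The vinylketene may be consumed by dimerisation or by O-acylation of phenol already formed faster than the ynol ether captures it, or the ynol ether may rearrange thermally before it reacts, so that ring A does not form cleanly. The fallback gives up the ring A construction and makes the C4–C8 bond by Friedel–Crafts arylation of a flavan-4-yl cation; it sets out from 3 and comes back at 28. Commercial 7-hydroxychromen-4-one is O-benzylated (BnBr, K2CO3, acetone) to 7-(benzyloxy)chromen-4-one F1. Conjugate addition of 4-(benzyloxy)phenylboronic acid, catalysed by Pd(OCOCF3)2 and 4-tert-butyl-2-(pyridin-2-yl)-4,5-dihydrooxazole (the ligand enantiomer that leads to 2S), gives (2S)-4′,7-bis(benzyloxy)flavan-4-one F2. NaBH4 reduces it to the 2,4-cis flavan-4-ol F3. BF3·OEt2 in CH2Cl2 at −78 °C with excess 3 ionises F3, and C8 of 3 should attack the cation anti to the 2-aryl group to give 28.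

Step 5. Insertion at the doubly ortho-substituted β-aryl enone may be slow, letting protodeboronation of the vinyl boron reagent win, or the facial selectivity may be poor. The fallback uses auxiliary-controlled cuprate addition; it sets out from 6 and comes back at 10. Knoevenagel–Doebner condensation of 6 with malonic acid (pyridine, piperidine) gives (E)-3-(hexa-O-benzyl-epigallocatechin-8-yl)acrylic acid F4. Its pivaloyl mixed anhydride acylates lithiated (S)-4-phenyloxazolidin-2-one to the N-enoyl oxazolidinone F5. CH2=CHMgBr with CuBr·SMe2 adds to the chelated s-cis imide anti to the phenyl group, giving the (3R)-3-vinyl imide F6. Me(MeO)NH·HCl with AlMe3 gives the N-methoxy-N-methylamide F7, and 4-(benzyloxy)phenylmagnesium bromide converts F7 into 10.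

Step 13. The oxyphosphonium of the 4-benzyloxybenzylic carbinol may ionise, which would erode the inversion at C2 or lead to elimination. The fallback forms the aryl C8a–O bond instead, with retention at C2; it sets out from 27 and comes back at 28. PhNTf2 with K2CO3 triflates only the phenol, giving aryl triflate F8. Oxidation of the carbinol with the periodinane DMP gives ketone F9. Reduction with (R)-2-methyl-CBS-oxazaborolidine and catecholborane gives the (S)-carbinol F10. Intramolecular C–O coupling with Pd(OAc)2, 2-(di-tert-butylphosphino)-1,1′-binaphthyl and K3PO4 in toluene at 80 °C closes ring C to 28.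

**Further compounds**

F1 | step 11 | 7-(benzyloxy)chromen-4-one | O=c1ccoc2cc(OCc3ccccc3)ccc12
F2 | step 11 | (2S)-4′,7-bis(benzyloxy)flavan-4-one | O=C1C[C@@H](c2ccc(OCc3ccccc3)cc2)Oc2cc(OCc3ccccc3)ccc12
F3 | step 11 | (2S,4S)-4′,7-bis(benzyloxy)flavan-4-ol (2,4-cis) | O[C@H]1C[C@@H](c2ccc(OCc3ccccc3)cc2)Oc2cc(OCc3ccccc3)ccc12
F4 | step 5 | (E)-3-(hexa-O-benzyl-epigallocatechin-8-yl)acrylic acid | OC(=O)/C=C/c1c(OCc3ccccc3)cc(OCc3ccccc3)c2c1O[C@H](c4cc(OCc5ccccc5)c(OCc5ccccc5)c(OCc5ccccc5)c4)[C@H](OCc3ccccc3)C2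
F5 | step 5 | (S)-4-phenyl-3-[(E)-3-(hexa-O-benzyl-epigallocatechin-8-yl)acryloyl]oxazolidin-2-one | O=C(/C=C/c1c(OCc3ccccc3)cc(OCc3ccccc3)c2c1O[C@H](c4cc(OCc5ccccc5)c(OCc5ccccc5)c(OCc5ccccc5)c4)[C@H](OCc3ccccc3)C2)N1[C@@H](c2ccccc2)COC1=O
F6 | step 5 | (S)-4-phenyl-3-[(3R)-3-(hexa-O-benzyl-epigallocatechin-8-yl)pent-4-enoyl]oxazolidin-2-one | O=C(C[C@H](C=C)c1c(OCc3ccccc3)cc(OCc3ccccc3)c2c1O[C@H](c4cc(OCc5ccccc5)c(OCc5ccccc5)c(OCc5ccccc5)c4)[C@H](OCc3ccccc3)C2)N1[C@@H](c2ccccc2)COC1=O
F7 | step 5 | (3R)-N-methoxy-N-methyl-3-(hexa-O-benzyl-epigallocatechin-8-yl)pent-4-enamide | CON(C)C(=O)C[C@H](C=C)c1c(OCc3ccccc3)cc(OCc3ccccc3)c2c1O[C@H](c4cc(OCc5ccccc5)c(OCc5ccccc5)c(OCc5ccccc5)c4)[C@H](OCc3ccccc3)C2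
F8 | step 13 | aryl triflate of 27 (carbinol R, free) | FC(F)(F)S(=O)(=O)Oc1cc(OCc2ccccc2)ccc1[C@H](c1c(OCc3ccccc3)cc(OCc3ccccc3)c2c1O[C@H](c4cc(OCc5ccccc5)c(OCc5ccccc5)c(OCc5ccccc5)c4)[C@H](OCc3ccccc3)C2)C[C@@H](O)c1ccc(OCc2ccccc2)cc1
F9 | step 13 | aryl triflate ketone | FC(F)(F)S(=O)(=O)Oc1cc(OCc2ccccc2)ccc1[C@H](c1c(OCc3ccccc3)cc(OCc3ccccc3)c2c1O[C@H](c4cc(OCc5ccccc5)c(OCc5ccccc5)c(OCc5ccccc5)c4)[C@H](OCc3ccccc3)C2)CC(=O)c1ccc(OCc2ccccc2)cc1
F10 | step 13 | aryl triflate (S)-carbinol | FC(F)(F)S(=O)(=O)Oc1cc(OCc2ccccc2)ccc1[C@H](c1c(OCc3ccccc3)cc(OCc3ccccc3)c2c1O[C@H](c4cc(OCc5ccccc5)c(OCc5ccccc5)c(OCc5ccccc5)c4)[C@H](OCc3ccccc3)C2)C[C@H](O)c1ccc(OCc2ccccc2)cc1
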